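## Retrosynthetic overview

1. The last skeletal bond is the ester's alkyl O–CH2 bond, made by opening spiro-epoxide 27 at its CH2 with the carboxylate of acid 10 (no acylation step); the tert-butyl ester is then cleaved.
2. The oxepinone ring of 27 comes from a two-carbon ring expansion of the cis-fused γ-lactol 18 by oxa-Michael/Horner–Wadsworth–Emmons annulation with phosphonoacrylate 23.
3. Lactol 18 comes from a dichloroketene [2+2] on cyclohexene 14 (sets the cis ring fusion, syn to the tertiary oxygen), then haloform-type cleavage; 14 comes from (S)-cryptone 12 and LiCH2Cl.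
4. Acid 10 comes from (R)-cryptone 4 by vinyl conjugate addition/enol triflation, Stille hydroxymethylation and cross-metathesis with a 2-(hydroxymethyl)acrylate.
5. Both cryptones come from 3-methylbutanal and butenone with either enantiomer of one organocatalyst. Ring order: cyclohexenone (each half), cyclobutanone, γ-lactol, oxepinone, oxirane (opened in the coupling).

Assumption: the SMILES is taken as drawn, so the isopropyl-bearing carbon is R in the acyl half and S in the lactone half, and the two halves come from opposite enantiomers of cryptone.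

## Route

Step 1
Reactants: 1 3-methylbutanal; 2 but-3-en-2-one
Product: 4 (4R)-4-(propan-2-yl)cyclohex-2-en-1-one [(R)-cryptone], via keto-aldehyde 3 (not isolated)
Conditions: (R)-α,α-diphenylprolinol trimethylsilyl ether (5 mol %), ethyl 3,4-dihydroxybenzoate (20 mol %), neat, 4 °C; then LiOH (0.1 equiv), iPrOH, rt
Reagents that add atoms: none
Why: Enamine-catalysed asymmetric Michael addition of the aldehyde to the enone (the diarylprolinol ether shields one enamine face, the steric-shielding model predicting the R centre from the (R)-catalyst), followed by intramolecular aldol condensation (Robinson-type annulation) that leaves the new stereocentre untouched.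

Step 2
Reactants: 4 (R)-cryptone
Product: 6 (3R,4R)-3-ethenyl-4-(propan-2-yl)cyclohex-1-en-1-yl trifluoromethanesulfonate, via magnesium enolate 5 (not isolated)
Conditions: CH2=CHMgBr, CuBr·SMe2 (20 mol %), THF, −78 °C; then Comins' reagent, −78 °C → rt
Reagents that add atoms: vinylmagnesium bromide, C=C[Mg]Br; N-(5-chloropyridin-2-yl)-1,1,1-trifluoro-N-(trifluoromethylsulfonyl)methanesulfonamide (Comins' reagent), FC(F)(F)S(=O)(=O)N(c1ccc(Cl)cn1)S(=O)(=O)C(F)(F)F
Why: Copper-catalysed conjugate addition of the vinyl Grignard reagent anti to the C4 isopropyl group sets the 3,4-trans relationship, and the regiodefined enolate is O-sulfonylated in situ (enolate trapping as the enol triflate).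

Step 3
Reactants: 6 enol triflate
Product: 7 [(3R,4R)-3-ethenyl-4-(propan-2-yl)cyclohex-1-en-1-yl]methanol
Conditions: Bu3SnCH2OH, Pd(PPh3)4 (5 mol %), LiCl, 1,4-dioxane, 100 °C
Reagents that add atoms: (tributylstannyl)methanol, OC[Sn](CCCC)(CCCC)CCCC
Why: Migita–Kosugi–Stille coupling of the enol triflate with the hydroxymethyl stannane gives the allylic alcohol directly and touches neither stereocentre.

Step 4
Reactants: 7 vinyl allylic alcohol
Product: 8 ethyl (2E)-2-(hydroxymethyl)-3-[(1R,6R)-3-(hydroxymethyl)-6-(propan-2-yl)cyclohex-2-en-1-yl]prop-2-enoate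
Conditions: ethyl 2-(hydroxymethyl)acrylate (5 equiv), second-generation Hoveyda–Grubbs catalyst RuCl2(H2IMes)(=CH-C6H4-2-OiPr) (10 mol %), 1,4-benzoquinone (10 mol %), toluene, 60 °C
Reagents that add atoms: ethyl 2-(hydroxymethyl)acrylate, C=C(CO)C(=O)OCC
Why: Olefin cross-metathesis of the monosubstituted vinyl group with the non-dimerising 1,1-disubstituted acrylate gives the trisubstituted enoate as the favoured E isomer (ester trans to the ring), while the trisubstituted ring alkene is inert.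

Step 5
Reactants: 8 ethyl ester
Product: 10 (2E)-2-(hydroxymethyl)-3-[(1R,6R)-3-(hydroxymethyl)-6-(propan-2-yl)cyclohex-2-en-1-yl]prop-2-enoic acid, via lithium carboxylate 9 (not isolated)
Conditions: LiOH·H2O, THF/H2O (3:1), rt; then 1 M HCl to pH 3
Reagents that add atoms: lithium hydroxide, [Li+].[OH-]
Why: Ester saponification (acyl substitution by hydroxide) proceeds without touching the alkene geometry or the stereocentres, since the carboxylate is not acidifying.

Step 6
Reactants: 1 3-methylbutanal; 2 but-3-en-2-one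
Product: 12 (4S)-4-(propan-2-yl)cyclohex-2-en-1-one [(S)-cryptone], via keto-aldehyde 11 (not isolated)
Conditions: (S)-α,α-diphenylprolinol trimethylsilyl ether (5 mol %), ethyl 3,4-dihydroxybenzoate (20 mol %), neat, 4 °C; then LiOH (0.1 equiv), iPrOH, rt
Reagents that add atoms: none
Why: The same enamine Michael addition/aldol condensation as in step 1, run with the antipodal catalyst, gives the S centre needed for the lactone half.

Step 7
Reactants: 12 (S)-cryptone
Product: 14 {[(1R,4S)-1-(chloromethyl)-4-(propan-2-yl)cyclohex-2-en-1-yl]oxy}triethylsilane, via lithium alkoxide 13 (not isolated)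
Conditions: ICH2Cl, MeLi·LiBr, Et2O/THF, −78 °C; then Et3SiOTf, −78 → −20 °C
Reagents that add atoms: chloroiodomethane, ClCI; triethylsilyl trifluoromethanesulfonate, CC[Si](CC)(CC)OS(=O)(=O)C(F)(F)F
Why: Barbier-type 1,2-addition of chloromethyllithium (iodine–lithium exchange in the presence of the enone) by axial attack, cis to the pseudo-equatorial isopropyl group, sets C1 (expected about 4:1, epimers separated), and the alkoxide is silylated before it can close to the epoxide.

Step 8
Reactants: 14 allylic silyl ether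
Product: 15 (1S,2S,5R,6S)-8,8-dichloro-5-(chloromethyl)-2-(propan-2-yl)-5-[(triethylsilyl)oxy]bicyclo[4.2.0]octan-7-one
Conditions: Cl3CCOCl, Zn(Cu), POCl3, Et2O, 25 °C, sonication
Reagents that add atoms: trichloroacetyl chloride, ClC(=O)C(Cl)(Cl)Cl
Why: Ketene–alkene [2+2] cycloaddition in which dichloroketene adds to the C2=C3 face anti to the pseudo-axial CH2Cl group and the isopropyl group, its carbonyl carbon bonding to C2 because positive charge develops at C3 away from the electron-poor C1, so the two new C–C bonds are cis to each other and syn to the C1 oxygen.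

Step 9
Reactants: 15 dichlorocyclobutanone
Product: 18 (3aS,4S,7R,7aS)-7-(chloromethyl)-3-hydroxy-4-(propan-2-yl)-7-[(triethylsilyl)oxy]hexahydro-2-benzofuran-1(3H)-one (lactol epimers at C3), via dichloromethyl carboxylate 16 (not isolated), via formyl carboxylate 17 (not isolated)
Conditions: LiOH·H2O, THF/H2O (2:1), 0 → 50 °C; then 1 M HCl to pH 3
Reagents that add atoms: lithium hydroxide, [Li+].[OH-]; water, O
Why: Haloform-type cleavage in which hydroxide adds to the strained cyclobutanone and expels the dichloromethyl carbanion, after which the cis carboxylate displaces chloride and the chlorolactone hydrolyses to the pseudo-acid lactol, the ring-fusion centres being untouched.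

Step 10
Reactants: 19 tert-butyl 2-(diethoxyphosphoryl)acetate
Product: 23 tert-butyl 2-(diethoxyphosphoryl)prop-2-enoate, via sodium enolate 20 (not isolated), via Mannich base 21 (not isolated), via ammonium iodide 22 (not isolated)
Conditions: NaH, THF, 0 °C; Me2N=CH2+ I−; then MeI, rt; then NaHCO3 (aq), CH2Cl2
Reagents that add atoms: N,N-dimethylmethyleneiminium iodide (Eschenmoser's salt), C=[N+](C)C.[I-]
Why: Mannich aminomethylation of the phosphonoacetate anion, N-quaternisation and E1cB loss of trimethylamine (α-methylenation) give the vinylphosphonate under non-acidic conditions that spare the tert-butyl ester.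

Step 11
Reactants: 18 lactol; 23 phosphonoacrylate
Product: 26 tert-butyl (5aR,6S,9R,9aS)-9-(chloromethyl)-1-oxo-6-(propan-2-yl)-9-[(triethylsilyl)oxy]-1,3,5a,6,7,8,9,9a-octahydro-2-benzoxepine-4-carboxylate, via formyl carboxylate 24 (not isolated), via phosphonate adduct 25 (not isolated)
Conditions: Cs2CO3 (1.2 equiv), MeCN, 0 °C → rt
Reagents that add atoms: none
Why: Proposed new method: base opens the pseudo-acid to its formyl carboxylate, the carboxylate oxygen adds in oxa-Michael fashion to the strongly electrophilic vinylphosphonate, and the phosphonate carbanion so formed closes the seven-membered ring by intramolecular Horner–Wadsworth–Emmons olefination (the ring forces the ring carbon cis to CH2O and the cis fusion is inherited from 18), the closest known reaction type being the tandem Michael/Horner–Wadsworth–Emmons annulation of 2-phosphonoacrylates with nitronate, phenoxide or alkoxide donors.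

Step 12
Reactants: 26 silyl-protected chlorohydrin lactone
Product: 27 tert-butyl (5aR,6S,9R,9aS)-1-oxo-6-(propan-2-yl)-1,5a,6,7,8,9a-hexahydro-3H-spiro[2-benzoxepine-9,2'-oxirane]-4-carboxylate
Conditions: Bu4NF, THF, 0 °C → rt
Reagents that add atoms: none
Why: Fluoride desilylation releases the tertiary alkoxide, which displaces the neighbouring primary chloride (intramolecular Williamson epoxide closure) with retention at the quaternary carbon.

Step 13
Reactants: 27 spiro-epoxide; 10 acid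
Product: 28 {(5aR,6S,9R,9aS)-4-(tert-butoxycarbonyl)-9-hydroxy-1-oxo-6-(propan-2-yl)-1,3,5a,6,7,8,9,9a-octahydro-2-benzoxepin-9-yl}methyl (2E)-2-(hydroxymethyl)-3-[(1R,6R)-3-(hydroxymethyl)-6-(propan-2-yl)cyclohex-2-en-1-yl]prop-2-enoate
Conditions: 10 (1.3 equiv), Cs2CO3 (0.3 equiv), DMF, 70 °C
Reagents that add atoms: none
Why: Base-catalysed SN2 opening of the 2,2-disubstituted epoxide at its CH2 terminus by the carboxylate of 10 (carboxylate alkylation) releases the tertiary alcohol with its configuration untouched, while the free hydroxyls of 10 do not compete and the weakly basic carboxylate does not enolise the lactone.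

Step 14
Reactants: 28 tert-butyl ester
Product: 29 (5aR,6S,9R,9aS)-9-hydroxy-9-({[(2E)-2-(hydroxymethyl)-3-[(1R,6R)-3-(hydroxymethyl)-6-(propan-2-yl)cyclohex-2-en-1-yl]prop-2-enoyl]oxy}methyl)-1-oxo-6-(propan-2-yl)-1,3,5a,6,7,8,9,9a-octahydro-2-benzoxepine-4-carboxylic acid (CNP0361406.3)
Conditions: CF3CO2H/CH2Cl2 (1:4), 0 °C; NaHCO3 (aq) work-up
Reagents that add atoms: none
Why: Acidolysis of the tert-butyl ester (E1 loss of 2-methylpropene) frees the conjugated acid, the tertiary alcohol being protected from ionisation by its electron-poor neighbours.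

## Compound list

1 | 3-methylbutanal | CC(C)CC=O | starting material
2 | but-3-en-2-one | CC(=O)C=C | starting material
3 | (2R)-5-oxo-2-(propan-2-yl)hexanal | CC(C)[C@H](C=O)CCC(C)=O | intermediate
4 | (4R)-4-(propan-2-yl)cyclohex-2-en-1-one | CC(C)[C@H]1CCC(=O)C=C1 | intermediate
5 | bromomagnesium (3R,4R)-3-ethenyl-4-(propan-2-yl)cyclohex-1-en-1-olate | CC(C)[C@H]1CCC(O[Mg]Br)=C[C@@H]1C=C | intermediate
6 | (3R,4R)-3-ethenyl-4-(propan-2-yl)cyclohex-1-en-1-yl trifluoromethanesulfonate (vinyl trans to isopropyl) | CC(C)[C@H]1CCC(OS(=O)(=O)C(F)(F)F)=C[C@@H]1C=C | intermediate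
7 | [(3R,4R)-3-ethenyl-4-(propan-2-yl)cyclohex-1-en-1-yl]methanol | CC(C)[C@H]1CCC(CO)=C[C@@H]1C=C | intermediate
8 | ethyl (2E)-2-(hydroxymethyl)-3-[(1R,6R)-3-(hydroxymethyl)-6-(propan-2-yl)cyclohex-2-en-1-yl]prop-2-enoate | CC(C)[C@H]1CCC(CO)=C[C@@H]1/C=C(\CO)C(=O)OCC | intermediate
9 | lithium (2E)-2-(hydroxymethyl)-3-[(1R,6R)-3-(hydroxymethyl)-6-(propan-2-yl)cyclohex-2-en-1-yl]prop-2-enoate | CC(C)[C@H]1CCC(CO)=C[C@@H]1/C=C(\CO)C(=O)[O-].[Li+] | intermediate
10 | (2E)-2-(hydroxymethyl)-3-[(1R,6R)-3-(hydroxymethyl)-6-(propan-2-yl)cyclohex-2-en-1-yl]prop-2-enoic acid | CC(C)[C@H]1CCC(CO)=C[C@@H]1/C=C(\CO)C(=O)O | intermediate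
11 | (2S)-5-oxo-2-(propan-2-yl)hexanal | CC(C)[C@@H](C=O)CCC(C)=O | intermediate
12 | (4S)-4-(propan-2-yl)cyclohex-2-en-1-one | CC(C)[C@@H]1CCC(=O)C=C1 | intermediate
13 | lithium (1R,4S)-1-(chloromethyl)-4-(propan-2-yl)cyclohex-2-en-1-olate | ClC[C@@]1([O-])CC[C@@H](C(C)C)C=C1.[Li+] | intermediate
14 | {[(1R,4S)-1-(chloromethyl)-4-(propan-2-yl)cyclohex-2-en-1-yl]oxy}triethylsilane (CH2Cl cis to isopropyl) | ClC[C@@]1(O[Si](CC)(CC)CC)CC[C@@H](C(C)C)C=C1 | intermediate
15 | (1S,2S,5R,6S)-8,8-dichloro-5-(chloromethyl)-2-(propan-2-yl)-5-[(triethylsilyl)oxy]bicyclo[4.2.0]octan-7-one (cis-fused; cyclobutanone anti to CH2Cl and isopropyl) | ClC[C@@]1(O[Si](CC)(CC)CC)CC[C@@H](C(C)C)[C@@H]2C(Cl)(Cl)C(=O)[C@@H]21 | intermediate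
16 | lithium (1S,2R,5S,6S)-2-(chloromethyl)-6-(dichloromethyl)-5-(propan-2-yl)-2-[(triethylsilyl)oxy]cyclohexane-1-carboxylate | ClC[C@@]1(O[Si](CC)(CC)CC)CC[C@@H](C(C)C)[C@H](C(Cl)Cl)[C@@H]1C(=O)[O-].[Li+] | intermediate
17 | lithium (1S,2R,5S,6S)-2-(chloromethyl)-6-formyl-5-(propan-2-yl)-2-[(triethylsilyl)oxy]cyclohexane-1-carboxylate | ClC[C@@]1(O[Si](CC)(CC)CC)CC[C@@H](C(C)C)[C@H](C=O)[C@@H]1C(=O)[O-].[Li+] | intermediate
18 | (3aS,4S,7R,7aS)-7-(chloromethyl)-3-hydroxy-4-(propan-2-yl)-7-[(triethylsilyl)oxy]hexahydro-2-benzofuran-1(3H)-one (both C3 epimers) | ClC[C@@]1(O[Si](CC)(CC)CC)CC[C@@H](C(C)C)[C@@H]2C(O)OC(=O)[C@@H]21 | intermediate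
19 | tert-butyl 2-(diethoxyphosphoryl)acetate | CCOP(=O)(CC(=O)OC(C)(C)C)OCC | starting material
20 | sodium 1-tert-butoxy-2-(diethoxyphosphoryl)ethen-1-olate (written as the carbanion) | CCOP(=O)(OCC)[CH-]C(=O)OC(C)(C)C.[Na+] | intermediate
21 | tert-butyl 2-(diethoxyphosphoryl)-3-(dimethylamino)propanoate | CCOP(=O)(OCC)C(CN(C)C)C(=O)OC(C)(C)C | intermediate
22 | 3-tert-butoxy-2-(diethoxyphosphoryl)-N,N,N-trimethyl-3-oxopropan-1-aminium iodide | CCOP(=O)(OCC)C(C[N+](C)(C)C)C(=O)OC(C)(C)C.[I-] | intermediate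
23 | tert-butyl 2-(diethoxyphosphoryl)prop-2-enoate | CCOP(=O)(OCC)C(=C)C(=O)OC(C)(C)C | intermediate
24 | cesium (1S,2R,5S,6S)-2-(chloromethyl)-6-formyl-5-(propan-2-yl)-2-[(triethylsilyl)oxy]cyclohexane-1-carboxylate | ClC[C@@]1(O[Si](CC)(CC)CC)CC[C@@H](C(C)C)[C@H](C=O)[C@@H]1C(=O)[O-].[Cs+] | intermediate
25 | 3-tert-butoxy-2-(diethoxyphosphoryl)-3-oxopropyl (1S,2R,5S,6S)-2-(chloromethyl)-6-formyl-5-(propan-2-yl)-2-[(triethylsilyl)oxy]cyclohexane-1-carboxylate (both epimers at the phosphonate carbon) | ClC[C@@]1(O[Si](CC)(CC)CC)CC[C@@H](C(C)C)[C@H](C=O)[C@@H]1C(=O)OCC(C(=O)OC(C)(C)C)P(=O)(OCC)OCC | intermediate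
26 | tert-butyl (5aR,6S,9R,9aS)-9-(chloromethyl)-1-oxo-6-(propan-2-yl)-9-[(triethylsilyl)oxy]-1,3,5a,6,7,8,9,9a-octahydro-2-benzoxepine-4-carboxylate | ClC[C@@]1(O[Si](CC)(CC)CC)CC[C@@H](C(C)C)[C@@H]2C=C(C(=O)OC(C)(C)C)COC(=O)[C@@H]21 | intermediate
27 | tert-butyl (5aR,6S,9R,9aS)-1-oxo-6-(propan-2-yl)-1,5a,6,7,8,9a-hexahydro-3H-spiro[2-benzoxepine-9,2'-oxirane]-4-carboxylate (epoxide oxygen cis to the lactone carbonyl) | C1O[C@@]12CC[C@@H](C(C)C)[C@@H]3C=C(C(=O)OC(C)(C)C)COC(=O)[C@@H]32 | intermediate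
28 | {(5aR,6S,9R,9aS)-4-(tert-butoxycarbonyl)-9-hydroxy-1-oxo-6-(propan-2-yl)-1,3,5a,6,7,8,9,9a-octahydro-2-benzoxepin-9-yl}methyl (2E)-2-(hydroxymethyl)-3-[(1R,6R)-3-(hydroxymethyl)-6-(propan-2-yl)cyclohex-2-en-1-yl]prop-2-enoate | CC(C)[C@H]1CCC(CO)=C[C@@H]1/C=C(\CO)C(=O)OC[C@@]1(O)CC[C@@H](C(C)C)[C@@H]2C=C(C(=O)OC(C)(C)C)COC(=O)[C@@H]21 | intermediate
29 | (5aR,6S,9R,9aS)-9-hydroxy-9-({[(2E)-2-(hydroxymethyl)-3-[(1R,6R)-3-(hydroxymethyl)-6-(propan-2-yl)cyclohex-2-en-1-yl]prop-2-enoyl]oxy}methyl)-1-oxo-6-(propan-2-yl)-1,3,5a,6,7,8,9,9a-octahydro-2-benzoxepine-4-carboxylic acid (CNP0361406.3) | CC(C)[C@H]1CCC(CO)=C[C@@H]1/C=C(\CO)C(=O)OC[C@@]1(O)CC[C@@H](C(C)C)[C@@H]2C=C(C(=O)O)COC(=O)[C@@H]21 | target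

## Step count and risks

Total step count: 14.
Longest linear sequence: 8 steps (steps 6, 7, 8, 9, 11, 12, 13, 14).

Three steps most likely to fail:

Step 8 (dichloroketene [2+2]). The alkene is flanked by a quaternary and a tertiary carbon, the regiochemistry rests on an inductive argument, and ZnCl2 may attack the allylic silyl ether. The fallback sets out from 12 and comes back at 18, and it builds the cis pair of carbon substituents by conjugate addition and kinetic protonation instead of cycloaddition. α-Iodination of 12 (I2, pyridine, CH2Cl2) gives (4S)-2-iodo-4-(propan-2-yl)cyclohex-2-en-1-one F1. Chloromethyllithium addition and silylation as in step 7 give {[(1S,4S)-1-(chloromethyl)-2-iodo-4-(propan-2-yl)cyclohex-2-en-1-yl]oxy}triethylsilane F2. Methoxycarbonylation (Pd(PPh3)4, CO, MeOH, Et3N, DMF, 60 °C) gives methyl (3S,6R)-6-(chloromethyl)-3-(propan-2-yl)-6-[(triethylsilyl)oxy]cyclohex-1-ene-1-carboxylate F3. Addition of (CH2=CH)2CuLi/Me3SiCl anti to the isopropyl group, then low-temperature protonation of the ketene acetal from the face opposite the new vinyl group, gives methyl (1S,2R,5S,6S)-2-(chloromethyl)-6-ethenyl-5-(propan-2-yl)-2-[(triethylsilyl)oxy]cyclohexane-1-carboxylate F4. Ozonolysis of the vinyl group (O3, CH2Cl2, −78 °C; Me2S) gives methyl (1S,2R,5S,6S)-2-(chloromethyl)-6-formyl-5-(propan-2-yl)-2-[(triethylsilyl)oxy]cyclohexane-1-carboxylate F5. LiOH hydrolysis and acidification then close the lactol 18.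

Step 11 (oxa-Michael/Horner–Wadsworth–Emmons ring expansion). A carboxylate is a weak Michael donor and the seven-membered olefination may lag behind side reactions of the free aldehyde. The fallback sets out from 18 and comes back at 26, and it closes the ring by metathesis instead. Alkylation of the carboxylate form of 18 with tert-butyl 2-(bromomethyl)acrylate (K2CO3, DMF) gives 2-(tert-butoxycarbonyl)prop-2-en-1-yl (1S,2R,5S,6S)-2-(chloromethyl)-6-formyl-5-(propan-2-yl)-2-[(triethylsilyl)oxy]cyclohexane-1-carboxylate F6. Wittig methylenation (Ph3P=CH2, THF, −78 °C) gives 2-(tert-butoxycarbonyl)prop-2-en-1-yl (1S,2R,5S,6S)-2-(chloromethyl)-6-ethenyl-5-(propan-2-yl)-2-[(triethylsilyl)oxy]cyclohexane-1-carboxylate F7. Ring-closing metathesis (second-generation Hoveyda–Grubbs catalyst, toluene, 80 °C) gives 26 with the ring alkene necessarily cis.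

Step 4 (cross-metathesis). The vinyl group sits on a crowded, doubly allylic ring carbon and the acrylate partner is 1,1-disubstituted, so conversion may be low and alkene migration may compete. The fallback sets out from 6 and comes back at 8, and it builds the acrylate by carbonyl olefination. Ozonolysis of the vinyl group of 6 (O3, CH2Cl2, −78 °C; Me2S; the enol triflate alkene is deactivated) gives (3R,4R)-3-formyl-4-(propan-2-yl)cyclohex-1-en-1-yl trifluoromethanesulfonate F8. Horner–Wadsworth–Emmons olefination with the carbanion generated in situ from ethyl 2-(diethoxyphosphoryl)acrylate and aqueous K2CO3 (hydroxide oxa-Michael adduct) gives ethyl (2E)-2-(hydroxymethyl)-3-[(1S,6R)-6-(propan-2-yl)-3-{[(trifluoromethyl)sulfonyl]oxy}cyclohex-2-en-1-yl]prop-2-enoate F9. Stille hydroxymethylation as in step 3 gives 8.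

Further compounds

F1 | step 8 | (4S)-2-iodo-4-(propan-2-yl)cyclohex-2-en-1-one | CC(C)[C@@H]1CCC(=O)C(I)=C1
F2 | step 8 | {[(1S,4S)-1-(chloromethyl)-2-iodo-4-(propan-2-yl)cyclohex-2-en-1-yl]oxy}triethylsilane | ClC[C@@]1(O[Si](CC)(CC)CC)CC[C@@H](C(C)C)C=C1I
F3 | step 8 | methyl (3S,6R)-6-(chloromethyl)-3-(propan-2-yl)-6-[(triethylsilyl)oxy]cyclohex-1-ene-1-carboxylate | ClC[C@@]1(O[Si](CC)(CC)CC)CC[C@@H](C(C)C)C=C1C(=O)OC
F4 | step 8 | methyl (1S,2R,5S,6S)-2-(chloromethyl)-6-ethenyl-5-(propan-2-yl)-2-[(triethylsilyl)oxy]cyclohexane-1-carboxylate | ClC[C@@]1(O[Si](CC)(CC)CC)CC[C@@H](C(C)C)[C@H](C=C)[C@@H]1C(=O)OC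
F5 | step 8 | methyl (1S,2R,5S,6S)-2-(chloromethyl)-6-formyl-5-(propan-2-yl)-2-[(triethylsilyl)oxy]cyclohexane-1-carboxylate | ClC[C@@]1(O[Si](CC)(CC)CC)CC[C@@H](C(C)C)[C@H](C=O)[C@@H]1C(=O)OC
F6 | step 11 | 2-(tert-butoxycarbonyl)prop-2-en-1-yl (1S,2R,5S,6S)-2-(chloromethyl)-6-formyl-5-(propan-2-yl)-2-[(triethylsilyl)oxy]cyclohexane-1-carboxylate | ClC[C@@]1(O[Si](CC)(CC)CC)CC[C@@H](C(C)C)[C@H](C=O)[C@@H]1C(=O)OCC(=C)C(=O)OC(C)(C)C
F7 | step 11 | 2-(tert-butoxycarbonyl)prop-2-en-1-yl (1S,2R,5S,6S)-2-(chloromethyl)-6-ethenyl-5-(propan-2-yl)-2-[(triethylsilyl)oxy]cyclohexane-1-carboxylate | ClC[C@@]1(O[Si](CC)(CC)CC)CC[C@@H](C(C)C)[C@H](C=C)[C@@H]1C(=O)OCC(=C)C(=O)OC(C)(C)C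
F8 | step 4 | (3R,4R)-3-formyl-4-(propan-2-yl)cyclohex-1-en-1-yl trifluoromethanesulfonate | CC(C)[C@H]1CCC(OS(=O)(=O)C(F)(F)F)=C[C@@H]1C=O
F9 | step 4 | ethyl (2E)-2-(hydroxymethyl)-3-[(1S,6R)-6-(propan-2-yl)-3-{[(trifluoromethyl)sulfonyl]oxy}cyclohex-2-en-1-yl]prop-2-enoate | CC(C)[C@H]1CCC(OS(=O)(=O)C(F)(F)F)=C[C@@H]1/C=C(\CO)C(=O)OCC
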